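A direct plan would start from the ready-made flavone apigenin A1, protect it as the 7-O-benzyl 4'-O-methyl ether A2, hydroxylate C8 with persulfate to A3, arylate the new hydroxyl by SNAr to the aldehyde A4, join A4 to the chloroketone A5 by carbene catalysis to the 1,3-diketone A6, then deprotect and cyclise in acid.
Weakest would be the Elbs hydroxylation at C8: such persulfate oxidations stall at low conversion with poor mass balance and would leave an air-sensitive 5,8-hydroquinone to be arylated at its hindered oxygen.
Next would be the carbene-catalysed acylation of the α-chloroketone: an intermolecular acyl-anion alkylation without precedent, competing with benzoin coupling and alkylation of the carbene, on the most advanced material.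
Last would be the closing step, which loads debenzylation, a double ortho-demethylation and the cyclodehydration onto the final intermediate and ends in hot HCl, the conditions under which a 5,7-dihydroxy-8-aryloxyflavone opens and recloses to its 6-aryloxy isomer (Wessely–Moser).

**Plan of the new route.** The target is an ether between C8 of an acacetin half (5,7-dihydroxy-4'-methoxyflavone) and C4' of a genkwanin half (5-hydroxy-7-methoxyflavone).
The retrosynthesis re-methylates both C5 hydroxyls (17), cuts both pyranone rings at the C4–C4a carbon–carbon bond (diacid 16), cuts the two enol-ether bonds O1–C2 (15 to 13 + 14; 12 to 10 + 11), and last cuts the diaryl ether on a plain phenol (5 + 6).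
Forward, the hindered ether is made first on benzene rings, and both rings C then arise together in the final ring-forming step; no flavone exists before it.
The enabling feature: both rings A are phloroglucinol rings, so C4a of each half is strongly nucleophilic. Ring A of the genkwanin half is a symmetric 3,5-dimethoxyphenoxy group. With O5 methylated, ring A of the acacetin half is a mirror-symmetric 2-aryloxy-5-methoxyresorcinol whose second carbon ortho to O1 (C8) already carries the ether oxygen.
Hence there is no C8 hydroxylation, no fragment union on a flavone and no hot acid on a free 5,7-dihydroxy-8-aryloxyflavone, and the 6/8 question cannot arise.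

Key step: step 8

Remark: compounds 1, 6, 11 and 14 are taken as commercial. The conjugate additions are drawn as their (Z) isomers; an (E)/(Z) mixture would be carried on unchanged, because the acid of step 8 equilibrates the enol ethers.

Step 1
Reactants: 1 5-methoxybenzene-1,3-diol
Product: 2 1-methoxy-3,5-bis(methoxymethoxy)benzene
Conditions: NaH (2.5 equiv), MOMCl (2.5 equiv), DMF, 0 → 25 °C
Reagents that add atoms: chloromethyl methyl ether COCCl
Why: Twofold Williamson etherification of the phenoxides with the reactive α-chloro ether gives the bis(acetal) ether, which withstands the organolithium and SNAr steps and supplies the two directing groups for step 2.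

Step 2
Reactants: 2 1-methoxy-3,5-bis(methoxymethoxy)benzene
Product: 5 4-methoxy-2,6-bis(methoxymethoxy)phenol, via aryllithium 3 (not isolated), via lithium aryltrimethoxyborate 4 (not isolated)
Conditions: n-BuLi (1.15 equiv), THF, 0 °C; B(OMe)3 (1.5 equiv), −78 → 0 °C; then AcOH, 30 % aq. H2O2, 0 → 25 °C
Reagents that add atoms: hydrogen peroxide OO
Why: Directed ortho-metalation followed by borylation and oxidation (aryl migration from boron to oxygen): OMOM is a much stronger director than OMe, so butyllithium should remove the proton flanked by both OMOM groups, and the carbon that becomes C8 of the acacetin half receives its oxygen before any ring is built.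

Step 3
Reactants: 5 4-methoxy-2,6-bis(methoxymethoxy)phenol; 6 4-fluorobenzaldehyde
Product: 7 4-[4-methoxy-2,6-bis(methoxymethoxy)phenoxy]benzaldehyde
Conditions: 6 (1.2 equiv), K2CO3 (2 equiv), degassed DMF, 100 °C, Ar
Reagents that add atoms: none
Why: Nucleophilic aromatic substitution through a Meisenheimer complex, in which the only free hydroxyl, a 2,6-dialkoxyphenoxide, displaces fluoride para to the formyl group, so that the hindered diaryl ether is made on a simple phenol with no second phenol to compete, air being excluded so that the electron-rich phenoxide is not oxidised to a quinone.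

Step 4
Reactants: 7 4-[4-methoxy-2,6-bis(methoxymethoxy)phenoxy]benzaldehyde
Product: 8 2-[4-(2,2-dibromoethenyl)phenoxy]-5-methoxy-1,3-bis(methoxymethoxy)benzene
Conditions: CBr4 (2 equiv), PPh3 (4 equiv), Et3N (1 equiv), CH2Cl2, 0 °C
Reagents that add atoms: carbon tetrabromide BrC(Br)(Br)Br
Why: First stage of the Corey–Fuchs alkyne synthesis (dibromo-olefination by the ylide Ph3P=CBr2), with triethylamine buffering traces of HBr so that the acetal ethers survive.

Step 5
Reactants: 8 2-[4-(2,2-dibromoethenyl)phenoxy]-5-methoxy-1,3-bis(methoxymethoxy)benzene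
Product: 10 methyl 3-{4-[4-methoxy-2,6-bis(methoxymethoxy)phenoxy]phenyl}prop-2-ynoate, via lithium acetylide 9 (not isolated)
Conditions: n-BuLi (2.1 equiv), THF, −78 °C; then ClCO2Me (1.5 equiv), −78 → 0 °C
Reagents that add atoms: methyl chloroformate COC(=O)Cl
Why: Second stage of the Corey–Fuchs sequence, in which bromine–lithium exchange and loss of LiBr with 1,2-shift (Fritsch–Buttenberg–Wiechell) give the lithium acetylide, which is C-acylated by the chloroformate to the arylpropiolate, the aryl MOM ethers being inert to butyllithium at −78 °C.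

Step 6
Reactants: 10 methyl 3-{4-[4-methoxy-2,6-bis(methoxymethoxy)phenoxy]phenyl}prop-2-ynoate; 11 3,5-dimethoxyphenol
Product: 13 methyl (2Z)-3-[4-(2,6-dihydroxy-4-methoxyphenoxy)phenyl]-3-(3,5-dimethoxyphenoxy)prop-2-enoate, via bis-MOM enol ether 12 (not isolated)
Conditions: 11 (1.5 equiv), Cs2CO3 (0.5 equiv), DMF, 70 °C, N2; aqueous work-up; then HCl (2 M) in MeOH/THF, 25 °C
Reagents that add atoms: none
Why: Base-mediated oxa-Michael addition of the phenoxide to the arylpropiolate (the first stage of a Ruhemann flavone synthesis) sets the O1–C2 bond of the genkwanin half, anti addition giving mainly the (Z) enol ether, and the acetal ethers are then cleaved by methanolic HCl, methanol trapping the methoxymethyl cation as dimethoxymethane while the push–pull enol ether, a vinylogous carbonate of the kind that tolerates even the strong acid of a Ruhemann cyclisation, should stay intact.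

Step 7
Reactants: 13 methyl (2Z)-3-[4-(2,6-dihydroxy-4-methoxyphenoxy)phenyl]-3-(3,5-dimethoxyphenoxy)prop-2-enoate; 14 methyl 3-(4-methoxyphenyl)prop-2-ynoate
Product: 15 methyl (2Z)-3-(3,5-dimethoxyphenoxy)-3-[4-(2-hydroxy-4-methoxy-6-{[(1Z)-3-methoxy-1-(4-methoxyphenyl)-3-oxoprop-1-en-1-yl]oxy}phenoxy)phenyl]prop-2-enoate
Conditions: 14 (0.8 equiv, slow addition), Cs2CO3 (0.3 equiv), DMF, 50 °C, N2; unreacted 13 recovered and recycled
Reagents that add atoms: none
Why: Second oxa-Michael addition, setting O1–C2 of the acacetin half: the two hydroxyl groups of 13 are equivalent, so mono-addition gives one compound whichever reacts, 14 is kept limiting so that the bis-adduct should stay minor, and the enol ether already present is a fully substituted, donor-stabilised acceptor that should not exchange its aryloxy group at 50 °C.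

Step 8
Reactants: 15 methyl (2Z)-3-(3,5-dimethoxyphenoxy)-3-[4-(2-hydroxy-4-methoxy-6-{[(1Z)-3-methoxy-1-(4-methoxyphenyl)-3-oxoprop-1-en-1-yl]oxy}phenoxy)phenyl]prop-2-enoate
Product: 17 8-[4-(5,7-dimethoxy-4-oxo-4H-chromen-2-yl)phenoxy]-7-hydroxy-5-methoxy-2-(4-methoxyphenyl)-4H-chromen-4-one, via diacid 16 (not isolated)
Conditions: LiOH·H2O (6 equiv), THF/MeOH/H2O, 40 °C; 1 M HCl to pH 2, extraction, drying; then P2O5 in MeSO3H (Eaton's reagent, 1:10 w/w), 0.02 M, 25 → 40 °C
Reagents that add atoms: none
Why: After saponification, each (Z)-β-aryloxyacrylic acid is turned by the anhydride medium into a mixed anhydride or acylium ion whose carbon (the later C4) attacks the ortho carbon of its aryloxy ring (the later C4a) in an intramolecular Friedel–Crafts acylation, which is the cyclisation stage of the Ruhemann flavone synthesis run twice in one flask. Each pyranone ring is thus closed at the C4–C4a carbon–carbon bond by a six-membered electrophilic aromatic substitution (6-exo-dig attack on the acylium carbon), the O1–C2 bonds having been set by the conjugate additions, and any (E) isomer is fed into the (Z) manifold by reversible protonation of the enol ether. No stereocentre is formed. The site selectivity is secured by the substrate: in the genkwanin half the two carbons ortho to the enol-ether oxygen of the 3,5-dimethoxyphenoxy ring are equivalent, and in the acacetin half one ortho carbon carries the diaryl ether oxygen, so only the carbon between O1 and the methoxy group is open and the 6-aryloxy isomer cannot form. Chemoselectivity rests on the phloroglucinol-type rings A being far more nucleophilic than the 4-methoxyphenyl and 4-aryloxyphenyl rings, whose attack would also need a five-membered indenone closure from the (E) isomer, and the product keeps C5–OMe in the acacetin half, so a ring-opening and reclosure (Wessely–Moser) has no free C5 hydroxyl to use.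

Step 9
Reactants: 17 8-[4-(5,7-dimethoxy-4-oxo-4H-chromen-2-yl)phenoxy]-7-hydroxy-5-methoxy-2-(4-methoxyphenyl)-4H-chromen-4-one
Product: 18 5,7-dihydroxy-8-[4-(5-hydroxy-7-methoxy-4-oxo-4H-chromen-2-yl)phenoxy]-2-(4-methoxyphenyl)-4H-chromen-4-one
Conditions: BCl3 (1 M in CH2Cl2, 6 equiv), CH2Cl2, −78 → 0 °C; MeOH, then aq. NaHCO3
Reagents that add atoms: none
Why: Chelation-controlled ether cleavage, in which BCl3 binds each C4 carbonyl together with the peri C5 methoxy oxygen so that chloride should remove only these two methyl groups, while the unchelated 7-methoxy group of the genkwanin half, the 4'-methoxy group and the diaryl ether stay untouched at or below 0 °C and no hot protic acid is present that could isomerise the 8-aryloxyflavone; the product is achiral.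

**Compound list**

1 | 5-methoxybenzene-1,3-diol (5-methoxyresorcinol) | COc1cc(O)cc(O)c1 | starting material
2 | 1-methoxy-3,5-bis(methoxymethoxy)benzene | COCOc1cc(OC)cc(OCOC)c1 | intermediate
3 | [4-methoxy-2,6-bis(methoxymethoxy)phenyl]lithium (formed in situ) | [Li]c1c(OCOC)cc(OC)cc1OCOC | intermediate
4 | lithium trimethoxy[4-methoxy-2,6-bis(methoxymethoxy)phenyl]borate (formed in situ) | [Li+].CO[B-](OC)(OC)c1c(OCOC)cc(OC)cc1OCOC | intermediate
5 | 4-methoxy-2,6-bis(methoxymethoxy)phenol | COCOc1cc(OC)cc(OCOC)c1O | intermediate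
6 | 4-fluorobenzaldehyde | O=Cc1ccc(F)cc1 | starting material
7 | 4-[4-methoxy-2,6-bis(methoxymethoxy)phenoxy]benzaldehyde | COCOc1cc(OC)cc(OCOC)c1Oc1ccc(C=O)cc1 | intermediate
8 | 2-[4-(2,2-dibromoethenyl)phenoxy]-5-methoxy-1,3-bis(methoxymethoxy)benzene | COCOc1cc(OC)cc(OCOC)c1Oc1ccc(C=C(Br)Br)cc1 | intermediate
9 | lithium {4-[4-methoxy-2,6-bis(methoxymethoxy)phenoxy]phenyl}ethynide (formed in situ) | [Li]C#Cc1ccc(Oc2c(OCOC)cc(OC)cc2OCOC)cc1 | intermediate
10 | methyl 3-{4-[4-methoxy-2,6-bis(methoxymethoxy)phenoxy]phenyl}prop-2-ynoate | COC(=O)C#Cc1ccc(Oc2c(OCOC)cc(OC)cc2OCOC)cc1 | intermediate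
11 | 3,5-dimethoxyphenol | COc1cc(O)cc(OC)c1 | starting material
12 | methyl (2Z)-3-(3,5-dimethoxyphenoxy)-3-{4-[4-methoxy-2,6-bis(methoxymethoxy)phenoxy]phenyl}prop-2-enoate (formed in situ) | COC(=O)/C=C(\Oc1cc(OC)cc(OC)c1)c1ccc(Oc2c(OCOC)cc(OC)cc2OCOC)cc1 | intermediate
13 | methyl (2Z)-3-[4-(2,6-dihydroxy-4-methoxyphenoxy)phenyl]-3-(3,5-dimethoxyphenoxy)prop-2-enoate | COC(=O)/C=C(\Oc1cc(OC)cc(OC)c1)c1ccc(Oc2c(O)cc(OC)cc2O)cc1 | intermediate
14 | methyl 3-(4-methoxyphenyl)prop-2-ynoate | COC(=O)C#Cc1ccc(OC)cc1 | starting material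
15 | methyl (2Z)-3-(3,5-dimethoxyphenoxy)-3-[4-(2-hydroxy-4-methoxy-6-{[(1Z)-3-methoxy-1-(4-methoxyphenyl)-3-oxoprop-1-en-1-yl]oxy}phenoxy)phenyl]prop-2-enoate | COC(=O)/C=C(\Oc1cc(OC)cc(OC)c1)c1ccc(Oc2c(O)cc(OC)cc2O/C(=C\C(=O)OC)c2ccc(OC)cc2)cc1 | intermediate
16 | (2Z)-3-[4-(2-{[(1Z)-2-carboxy-1-(4-methoxyphenyl)ethenyl]oxy}-6-hydroxy-4-methoxyphenoxy)phenyl]-3-(3,5-dimethoxyphenoxy)prop-2-enoic acid (formed in situ) | OC(=O)/C=C(\Oc1cc(OC)cc(OC)c1)c1ccc(Oc2c(O)cc(OC)cc2O/C(=C\C(O)=O)c2ccc(OC)cc2)cc1 | intermediate
17 | 8-[4-(5,7-dimethoxy-4-oxo-4H-chromen-2-yl)phenoxy]-7-hydroxy-5-methoxy-2-(4-methoxyphenyl)-4H-chromen-4-one | COc1ccc(-c2cc(=O)c3c(OC)cc(O)c(Oc4ccc(-c5cc(=O)c6c(OC)cc(OC)cc6o5)cc4)c3o2)cc1 | intermediate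
18 | 5,7-dihydroxy-8-[4-(5-hydroxy-7-methoxy-4-oxo-4H-chromen-2-yl)phenoxy]-2-(4-methoxyphenyl)-4H-chromen-4-one (CNP0124888.0, achiral) | COc1ccc(-c2cc(=O)c3c(O)cc(O)c(Oc4ccc(-c5cc(=O)c6c(O)cc(OC)cc6o5)cc4)c3o2)cc1 | target

**Step count and risks**

Total: 9 steps, all in one linear sequence from 1; longest linear sequence: 9 steps.

Step 8 (twofold ring closure). In the strongly acidic medium one or both aryl enol ethers may be cleaved by protonation at C3 and loss of the phenol before the acylium ion has closed. The second closure may also lag, so that the free C7 hydroxyl is acylated between molecules and esters or oligomers build up. The fallback uses neither enol ethers nor strong acid; it sets out from 7 and comes back at 17. Claisen–Schmidt condensation of 7 with 1-(2-hydroxy-4,6-dimethoxyphenyl)ethan-1-one (KOH, EtOH, 25 °C) should give the chalcone (2E)-1-(2-hydroxy-4,6-dimethoxyphenyl)-3-{4-[4-methoxy-2,6-bis(methoxymethoxy)phenoxy]phenyl}prop-2-en-1-one F1. Oxidative cyclisation (I2 cat., DMSO, 130 °C) followed by HCl/MeOH should give the flavone diol 2-[4-(2,6-dihydroxy-4-methoxyphenoxy)phenyl]-5,7-dimethoxy-4H-chromen-4-one F2. A thermal Mentzer annulation of F2 with ethyl 3-(4-methoxyphenyl)-3-oxopropanoate (neat, 240 °C) should then give 17. C-acylation can only occur at the two equivalent free ring carbons, the ring can only close through the hydroxyl next to the new acyl group, and the first acyl group deactivates the ring against a second.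

Step 7 (mono-addition to the symmetric diol). Addition may go on to the second, equivalent hydroxyl, and on long exposure to base the aryloxy groups may exchange between phenoxide and enol ether, which would scramble the two arms. The fallback replaces the O-vinylation by a self-limiting C-acylation; it sets out from 13 and comes back at 17. Saponification and single ring closure of 13 (LiOH; then P2O5 in MeSO3H) should give the flavone diol F2 named above. C-acetylation (BF3·OEt2, AcOH, 80 °C), which stops after one acyl group because the ketone deactivates the ring and holds the neighbouring hydroxyl in a hydrogen bond, should give 2-[4-(3-acetyl-2,6-dihydroxy-4-methoxyphenoxy)phenyl]-5,7-dimethoxy-4H-chromen-4-one F3. Claisen–Schmidt condensation with 4-methoxybenzaldehyde (KOH, EtOH) should give the chalcone (2E)-1-(3-{4-[5,7-dimethoxy-4-oxo-4H-chromen-2-yl]phenoxy}-2,4-dihydroxy-6-methoxyphenyl)-3-(4-methoxyphenyl)prop-2-en-1-one F4. Oxidative cyclisation (I2 cat., DMSO, 130 °C) through the hydroxyl ortho to the ketone, which is the one next to the ether oxygen, should give 17.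

Step 6 (unmasking next to an enol ether). While the acetal ethers are cleaved, acid may exchange the 3,5-dimethoxyphenoxy group of the enol ether for methoxide or hydrolyse it to the β-keto ester. The fallback inverts the order; it sets out from 10 and comes back at 13. The MOM groups of 10 are removed first (HCl, MeOH/THF, 25 °C; the alkynoate is inert to acid) to give methyl 3-[4-(2,6-dihydroxy-4-methoxyphenoxy)phenyl]prop-2-ynoate F5. The conjugate addition is then run with a large excess of 11 (5 equiv, Cs2CO3, DMF, 60 °C), so that the hindered hydroxyls of F5 cannot compete for the alkynoate, and should give 13.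

**Further compounds**

F1 | step 8 | (2E)-1-(2-hydroxy-4,6-dimethoxyphenyl)-3-{4-[4-methoxy-2,6-bis(methoxymethoxy)phenoxy]phenyl}prop-2-en-1-one | COCOc1cc(OC)cc(OCOC)c1Oc1ccc(/C=C/C(=O)c2c(O)cc(OC)cc2OC)cc1
F2 | step 8 | 2-[4-(2,6-dihydroxy-4-methoxyphenoxy)phenyl]-5,7-dimethoxy-4H-chromen-4-one | O=c1cc(-c2ccc(Oc3c(O)cc(OC)cc3O)cc2)oc2cc(OC)cc(OC)c12
F3 | step 7 | 2-[4-(3-acetyl-2,6-dihydroxy-4-methoxyphenoxy)phenyl]-5,7-dimethoxy-4H-chromen-4-one | CC(=O)c1c(OC)cc(O)c(Oc2ccc(cc2)-c2cc(=O)c3c(OC)cc(OC)cc3o2)c1O
F4 | step 7 | (2E)-1-(3-{4-[5,7-dimethoxy-4-oxo-4H-chromen-2-yl]phenoxy}-2,4-dihydroxy-6-methoxyphenyl)-3-(4-methoxyphenyl)prop-2-en-1-one | COc1ccc(/C=C/C(=O)c2c(OC)cc(O)c(Oc3ccc(cc3)-c3cc(=O)c4c(OC)cc(OC)cc4o3)c2O)cc1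
F5 | step 6 | methyl 3-[4-(2,6-dihydroxy-4-methoxyphenoxy)phenyl]prop-2-ynoate | COC(=O)C#Cc1ccc(Oc2c(O)cc(OC)cc2O)cc1
A1 | direct plan | apigenin, 5,7-dihydroxy-2-(4-hydroxyphenyl)-4H-chromen-4-one | O=c1cc(-c2ccc(O)cc2)oc2cc(O)cc(O)c12
A2 | direct plan | 7-(benzyloxy)-5-hydroxy-2-(4-methoxyphenyl)-4H-chromen-4-one | COc1ccc(cc1)-c1cc(=O)c2c(O)cc(OCc3ccccc3)cc2o1
A3 | direct plan | 7-(benzyloxy)-5,8-dihydroxy-2-(4-methoxyphenyl)-4H-chromen-4-one | COc1ccc(cc1)-c1cc(=O)c2c(O)cc(OCc3ccccc3)c(O)c2o1
A4 | direct plan | 4-{[7-(benzyloxy)-5-hydroxy-2-(4-methoxyphenyl)-4-oxo-4H-chromen-8-yl]oxy}benzaldehyde | COc1ccc(cc1)-c1cc(=O)c2c(O)cc(OCc3ccccc3)c(Oc3ccc(C=O)cc3)c2o1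
A5 | direct plan | 2-chloro-1-(2,4,6-trimethoxyphenyl)ethan-1-one | COc1cc(OC)c(C(=O)CCl)c(OC)c1
A6 | direct plan | 1-(4-{[7-(benzyloxy)-5-hydroxy-2-(4-methoxyphenyl)-4-oxo-4H-chromen-8-yl]oxy}phenyl)-3-(2,4,6-trimethoxyphenyl)propane-1,3-dione | COc1ccc(cc1)-c1cc(=O)c2c(O)cc(OCc3ccccc3)c(Oc3ccc(cc3)C(=O)CC(=O)c3c(OC)cc(OC)cc3OC)c2o1
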